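75.0% of the Z charged is what the G in the east flask can bring to X, because the scheme Z + G ⇌ D, G + D → X spends two G on each X. The same count gives 25.0% in north-west, so G is the limiting reagent in both flasks.

the same everywhere: Z 0.020 M

| run | G | Q | remark | time |
|---|---|---|---|---|
| spring | 8.9 mM | 4 mM | run made earlier |  |
| autumn | 17 mM | 4 mM | run made earlier |  |
| north-west | 10.0 mM | 4.00 mM |  | 4.0 d |
| east | 30.0 mM | 4.00 mM |  | 4.0 d |

| run | time / d | X / % | Z / % | D / % |
|---|---|---|---|---|
| spring | 0.250 | 1.3 | 94.6 | 3.4 |
| spring | 0.625 | 3.3 | 94.4 | 3.0 |
| spring | 1.25 | 4.1 | 91.8 | 2.5 |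
| spring | 2.08 | 5.9 | 91.1 | 2.1 |
| spring | 3.00 | 7.9 | 90.3 | 2.8 |
| autumn | 0.208 | 4.0 | 88.6 | 7.1 |
| autumn | 0.417 | 8.2 | 86.7 | 5.4 |
| autumn | 0.833 | 11.7 | 83.0 | 3.8 |
| autumn | 1.67 | 18.1 | 79.5 | 3.5 |
| autumn | 3.00 | 22.8 | 75.2 | 2.1 |

(scatter of a reading: 0.5 percentage points)

- what may be going on: Z + G <-> D; G + D -> X; Q + G <-> L

- which of these there is most of at the end, counted by the Z in it, north-west (Z / D / X)
- which of these there is most of at the end, counted by the Z in it, east (Z / D / X)
- how much there is at the end of the one of these that leads, in percent of the Z charged: north-west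
- how much there is at the end of the one of these that leads, in percent of the Z charged: east

That ceiling is the late end of my reckoning, and the speed is the early end. D stays small and follows G: the first autumn reading of D is about twice the first spring one, with about twice the G. So I take D as proportional to G times Z, which makes the rate of X, a constant times G times D, go with G squared. While Z stays near its charge, such a loss of G joins both ends simply: if s is the share of the ceiling reached, the odds of s (reached over unreached) grow in proportion to time and, with the charge of Z held as it is in these flasks, to the equivalents of G per Z.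

At 3.00 d the spring run reads 35.5% of its ceiling, which gives 0.412 d⁻¹. The autumn run reads 53.6%, which gives 0.454 d⁻¹. I carry their mean, 0.433 d⁻¹, the burn constant: the growth of those odds per day and per equivalent of G.

For north-west this gives X at 11.6%, so Z leads. For east it gives X at 54.2%, which leaves 45.8% for Z and D together, so I say X leads there. Z does not stay near its charge in east, so my number leans high.

The forecast names Z in both flasks, at 85.5% in north-west and 50% in east, and says of east “It is almost a tie”. We part on the leader in east.

The flasks give Z at 87.3% in north-west and X at 51.8% in east, with Z there at 46.4%.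

    Z + G ⇌ D (K = 7.00 M⁻¹, k = 9.68 M⁻¹ h⁻¹)
    G + D → X (k = 10.4 M⁻¹ h⁻¹)
    Q + G ⇌ L (K = 510 M⁻¹, k = 19.4 M⁻¹ h⁻¹)

The main reason for X in east is the G charge: with the difference in G taken away, so that east holds north-west's G, X ends at 11.0% in place of 51.8%. Read back from east, the burn constant is 0.372 d⁻¹, lower than 0.433 d⁻¹, with Z down to 46.4%. In a further flask like north-west but charged with 0.040 M of G, the ceiling is 100%, and the carried 0.433 d⁻¹ gives X at 77.6%; that flask stands at 70.7% of X, with 27.8% of Z.

The readings are calculated on assumed constants; noise was put on by code.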